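**Retrosynthetic overview**
1. The target is a linear tridepside, ring A–CO2–ring B–CO2–ring C. Cutting the two aryl ester C–O bonds (A/BC last, B/C before it) gives the ring A acid 17, the ring B acid 11 and the ring C phenol 10.
2. All three monomers come from one building block, methyl orsellinate 7, by regioselective O-alkylation that exploits the free 4-OH against the chelated 2-OH.
3. Compound 7 comes from aromatisation of methyl dihydroorsellinate 4. Compound 4 comes from an intermolecular Michael addition of methyl acetoacetate to methyl crotonate with Dieckmann closure in the same flask.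
4. Order of events: the carbocycle is formed once (step 1) and aromatised (steps 2–3). It is then split into rings C, B and A (steps 4–7 and 10–12). Ester B–C is made, then ester A–BC, and the route ends with a hydrogenolysis.

**Assumption:** the target has no stereocentre and is achiral, so no enantiocontrol is needed. The transient sp3 centres of 3, 4 and 5 are carried as mixtures and are erased on aromatisation.

**Step 1**
Reactants: 1 methyl acetoacetate; 2 methyl (E)-crotonate
Product: 4 methyl 6-methyl-2,4-dioxocyclohexane-1-carboxylate (methyl dihydroorsellinate), via Michael adduct 3 (not isolated)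
Conditions: NaOMe (1.1 equiv), MeOH, reflux, 16 h; then cold 2 M HCl
Reagents that add atoms: none
Why: An intermolecular Michael addition of the acetoacetate enolate to the crotonate β-carbon makes the key C–C bond, the acetyl-methyl enolate of 3 closes the six-membered ring by Dieckmann (intramolecular Claisen) condensation, and deprotonation of the 1,3-dione drives the sequence, while the two unselectively formed stereocentres are erased in step 2.

**Step 2**
Reactants: 4 methyl 6-methyl-2,4-dioxocyclohexane-1-carboxylate
Product: 6 methyl 3,5-dibromo-2,4-dihydroxy-6-methylbenzoate, via 3-bromo dione 5 (not isolated)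
Conditions: Br2 (3.05 equiv), AcOH, 10 °C to rt, 16 h; pour into water, filter
Reagents that add atoms: bromine, BrBr
Why: In this bromination–dehydrobromination aromatisation, α-bromination of the enolised dione and loss of HBr give the resorcinol, and electrophilic aromatic bromination of both free ring positions then funnels everything into one crystalline product.

**Step 3**
Reactants: 6 methyl 3,5-dibromo-2,4-dihydroxy-6-methylbenzoate
Product: 7 methyl 2,4-dihydroxy-6-methylbenzoate (methyl orsellinate)
Conditions: H2 (1 atm), 10% Pd/C, NaOAc (2.5 equiv), MeOH, rt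
Reagents that add atoms: none
Why: Catalytic hydrodehalogenation cleaves both aryl C–Br bonds quickly and leaves the ester, the phenols and the arene untouched, with NaOAc taking up the HBr.

**Step 4**
Reactants: 7 methyl orsellinate
Product: 8 methyl 4-(benzyloxy)-2-hydroxy-6-methylbenzoate
Conditions: BnBr (1.05 equiv), K2CO3 (1.2 equiv), acetone, reflux
Reagents that add atoms: benzyl bromide, BrCc1ccccc1
Why: This Williamson ether synthesis is selective for the more acidic, unhindered 4-OH because the 2-OH is locked in a hydrogen bond to the ester carbonyl.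

**Step 5**
Reactants: 8 methyl 4-(benzyloxy)-2-hydroxy-6-methylbenzoate
Product: 9 methyl 4-(benzyloxy)-2-methoxy-6-methylbenzoate
Conditions: MeI (3 equiv), K2CO3 (3 equiv), DMF, 45 °C
Reagents that add atoms: iodomethane, CI
Why: A Williamson methylation with excess MeI in a dipolar aprotic solvent forces alkylation of the only remaining, chelated phenol.

**Step 6**
Reactants: 9 methyl 4-(benzyloxy)-2-methoxy-6-methylbenzoate
Product: 10 methyl 4-hydroxy-2-methoxy-6-methylbenzoate (ring C phenol)
Conditions: H2 (1 atm), 10% Pd/C, EtOAc, rt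
Reagents that add atoms: none
Why: Catalytic hydrogenolysis cleaves the benzyl aryl ether cleanly, and the methyl ether and methyl ester are inert to it.

**Step 7**
Reactants: 9 methyl 4-(benzyloxy)-2-methoxy-6-methylbenzoate
Product: 11 4-(benzyloxy)-2-methoxy-6-methylbenzoic acid (ring B acid)
Conditions: KOH (5 equiv), DMSO–H2O 4:1, 90 °C; then 2 M HCl, 0 °C, pH 2
Reagents that add atoms: potassium hydroxide, [K+].[OH-]
Why: Poorly solvated hydroxide in aqueous DMSO saponifies the 2,6-disubstituted benzoate, both ethers are stable to base, and cold acidification avoids decarboxylation of the electron-rich acid.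

**Step 8**
Reactants: 11 4-(benzyloxy)-2-methoxy-6-methylbenzoic acid; 10 methyl 4-hydroxy-2-methoxy-6-methylbenzoate
Product: 13 methyl 4-{[4-(benzyloxy)-2-methoxy-6-methylbenzoyl]oxy}-2-methoxy-6-methylbenzoate, via mixed trifluoroacetic anhydride 12 (not isolated)
Conditions: (CF3CO)2O (4 equiv), dry toluene, rt, 4 h; evaporate
Reagents that add atoms: trifluoroacetic anhydride, O=C(OC(=O)C(F)(F)F)C(F)(F)F (its CF3CO group sits only in intermediate 12; none of its atoms remain in 13)
Why: In this mixed-anhydride esterification the electron-rich, hindered acid forms an acylium-like acyl trifluoroacetate that is small enough to acylate the single free, unhindered phenol of 10.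

**Step 9**
Reactants: 13 didepside benzyl ether
Product: 14 methyl 4-[(4-hydroxy-2-methoxy-6-methylbenzoyl)oxy]-2-methoxy-6-methylbenzoate
Conditions: H2 (1 atm), 10% Pd/C, EtOAc, rt
Reagents that add atoms: none
Why: Benzyl ether hydrogenolysis in a non-nucleophilic solvent frees the ring B 4-OH without alcoholysis of the aryl ester bond.

**Step 10**
Reactants: 7 methyl orsellinate
Product: 15 methyl 2-hydroxy-4-methoxy-6-methylbenzoate (methyl everninate)
Conditions: MeI (1.05 equiv), K2CO3 (1.2 equiv), acetone, reflux
Reagents that add atoms: iodomethane, CI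
Why: A Williamson methylation with one equivalent of MeI shows the same selectivity as step 4, so the free 4-OH reacts and the chelated 2-OH stays.

**Step 11**
Reactants: 15 methyl everninate
Product: 16 methyl 2-(benzyloxy)-4-methoxy-6-methylbenzoate
Conditions: BnBr (1.5 equiv), K2CO3 (3 equiv), DMF, 65 °C
Reagents that add atoms: benzyl bromide, BrCc1ccccc1
Why: A Williamson benzylation under forcing conditions caps the only remaining phenol, so the ring A acid cannot self-condense during coupling.

**Step 12**
Reactants: 16 methyl 2-(benzyloxy)-4-methoxy-6-methylbenzoate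
Product: 17 2-(benzyloxy)-4-methoxy-6-methylbenzoic acid (ring A acid)
Conditions: KOH (6 equiv), DMSO–H2O 4:1, 95 °C; then 2 M HCl, 0 °C, pH 2
Reagents that add atoms: potassium hydroxide, [K+].[OH-]
Why: The hindered ester is saponified as in step 7, the ethers are inert to base, and cold work-up suppresses decarboxylation.

**Step 13**
Reactants: 17 2-(benzyloxy)-4-methoxy-6-methylbenzoic acid; 14 didepside phenol
Product: 19 methyl 4-[(4-{[2-(benzyloxy)-4-methoxy-6-methylbenzoyl]oxy}-2-methoxy-6-methylbenzoyl)oxy]-2-methoxy-6-methylbenzoate, via mixed trifluoroacetic anhydride 18 (not isolated)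
Conditions: (CF3CO)2O (4 equiv), dry toluene, rt, 4–6 h; evaporate
Reagents that add atoms: trifluoroacetic anhydride, O=C(OC(=O)C(F)(F)F)C(F)(F)F (its CF3CO group sits only in intermediate 18; none of its atoms remain in 19)
Why: This is the same mixed-anhydride esterification as step 8, and 14 offers one unhindered phenol on an ester-deactivated ring, so O-acylation wins over Friedel–Crafts C-acylation.

**Step 14**
Reactants: 19 tridepside benzyl ether
Product: 20 methyl 4-({4-[(2-hydroxy-4-methoxy-6-methylbenzoyl)oxy]-2-methoxy-6-methylbenzoyl}oxy)-2-methoxy-6-methylbenzoate (target)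
Conditions: H2 (1 atm), 10% Pd/C, EtOAc, rt
Reagents that add atoms: none
Why: The final benzyl ether hydrogenolysis unveils the ring A 2-OH under neutral conditions that leave both depside bonds, the methyl ester and the three methyl ethers intact.

**Compound list**
1 | methyl acetoacetate | CC(=O)CC(=O)OC | starting material
2 | methyl (E)-crotonate | C/C=C/C(=O)OC | starting material
3 | dimethyl 2-acetyl-3-methylpentanedioate (Michael adduct; not isolated; stereoisomer mixture) | COC(=O)CC(C)C(C(C)=O)C(=O)OC | intermediate
4 | methyl 6-methyl-2,4-dioxocyclohexane-1-carboxylate (racemic; diastereomer and enol mixture) | COC(=O)C1C(C)CC(=O)CC1=O | intermediate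
5 | methyl 3-bromo-6-methyl-2,4-dioxocyclohexane-1-carboxylate (not isolated; stereoisomer mixture) | COC(=O)C1C(C)CC(=O)C(Br)C1=O | intermediate
6 | methyl 3,5-dibromo-2,4-dihydroxy-6-methylbenzoate | COC(=O)c1c(C)c(Br)c(O)c(Br)c1O | intermediate
7 | methyl 2,4-dihydroxy-6-methylbenzoate (methyl orsellinate) | COC(=O)c1c(C)cc(O)cc1O | intermediate
8 | methyl 4-(benzyloxy)-2-hydroxy-6-methylbenzoate | COC(=O)c1c(C)cc(OCc2ccccc2)cc1O | intermediate
9 | methyl 4-(benzyloxy)-2-methoxy-6-methylbenzoate | COC(=O)c1c(C)cc(OCc2ccccc2)cc1OC | intermediate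
10 | methyl 4-hydroxy-2-methoxy-6-methylbenzoate | COC(=O)c1c(C)cc(O)cc1OC | intermediate
11 | 4-(benzyloxy)-2-methoxy-6-methylbenzoic acid | OC(=O)c1c(C)cc(OCc2ccccc2)cc1OC | intermediate
12 | 4-(benzyloxy)-2-methoxy-6-methylbenzoic trifluoroacetic anhydride (not isolated) | FC(F)(F)C(=O)OC(=O)c1c(C)cc(OCc2ccccc2)cc1OC | intermediate
13 | methyl 4-{[4-(benzyloxy)-2-methoxy-6-methylbenzoyl]oxy}-2-methoxy-6-methylbenzoate | COC(=O)c1c(C)cc(OC(=O)c2c(C)cc(OCc3ccccc3)cc2OC)cc1OC | intermediate
14 | methyl 4-[(4-hydroxy-2-methoxy-6-methylbenzoyl)oxy]-2-methoxy-6-methylbenzoate | COC(=O)c1c(C)cc(OC(=O)c2c(C)cc(O)cc2OC)cc1OC | intermediate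
15 | methyl 2-hydroxy-4-methoxy-6-methylbenzoate (methyl everninate) | COC(=O)c1c(C)cc(OC)cc1O | intermediate
16 | methyl 2-(benzyloxy)-4-methoxy-6-methylbenzoate | COC(=O)c1c(C)cc(OC)cc1OCc1ccccc1 | intermediate
17 | 2-(benzyloxy)-4-methoxy-6-methylbenzoic acid | OC(=O)c1c(C)cc(OC)cc1OCc1ccccc1 | intermediate
18 | 2-(benzyloxy)-4-methoxy-6-methylbenzoic trifluoroacetic anhydride (not isolated) | FC(F)(F)C(=O)OC(=O)c1c(C)cc(OC)cc1OCc1ccccc1 | intermediate
19 | methyl 4-[(4-{[2-(benzyloxy)-4-methoxy-6-methylbenzoyl]oxy}-2-methoxy-6-methylbenzoyl)oxy]-2-methoxy-6-methylbenzoate | COC(=O)c1c(C)cc(OC(=O)c2c(C)cc(OC(=O)c3c(C)cc(OC)cc3OCc3ccccc3)cc2OC)cc1OC | intermediate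
20 | methyl 4-({4-[(2-hydroxy-4-methoxy-6-methylbenzoyl)oxy]-2-methoxy-6-methylbenzoyl}oxy)-2-methoxy-6-methylbenzoate (CNP0362907.0; achiral) | COC(=O)c1c(C)cc(OC(=O)c2c(C)cc(OC(=O)c3c(C)cc(OC)cc3O)cc2OC)cc1OC | target

**Total step count:** 14.
**Longest linear sequence:** 10 (steps 1, 2, 3, 4, 5, 7, 8, 9, 13, 14).

**Three steps most likely to fail**

**Step 13.** The most hindered acid must acylate a phenol that already holds a depside bond. The acylation may be slow, the acid may scramble the existing aryl ester, and some C-acylation is possible.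

The fallback reverses the order of assembly. Acid 17 then meets a monomeric phenol, and the last ester bond repeats the acid type and the phenol of step 8. It sets out from 11 and 17, uses 10 as made in the main route, and comes back at 19.
- Hydrogenolysis of 11 (H2, 10% Pd/C, EtOAc) gives 4-hydroxy-2-methoxy-6-methylbenzoic acid F4.
- Allyl bromide with KHCO3 in DMF at rt alkylates only the carboxylate and gives allyl 4-hydroxy-2-methoxy-6-methylbenzoate F5.
- Acid 17 is activated with (CF3CO)2O to 18 as before and acylates F5. This gives allyl 4-{[2-(benzyloxy)-4-methoxy-6-methylbenzoyl]oxy}-2-methoxy-6-methylbenzoate F6.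
- Zerovalent palladium catalysis (Pd(PPh3)4, N-methylaniline, THF, rt) removes the allyl group and spares the benzyl ether and the aryl ester. The product is 4-{[2-(benzyloxy)-4-methoxy-6-methylbenzoyl]oxy}-2-methoxy-6-methylbenzoic acid F7.
- (CF3CO)2O in toluene converts F7 into 4-{[2-(benzyloxy)-4-methoxy-6-methylbenzoyl]oxy}-2-methoxy-6-methylbenzoic trifluoroacetic anhydride F8, which acylates 10 to give 19.

**Step 12.** The ester carbonyl is flanked by a methyl and a benzyloxy group, so hydrolysis may stall. Harsher heating risks decarboxylation.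

The fallback replaces acyl substitution by a redox adjustment. It sets out from 16 and comes back at 17.
- LiAlH4 in THF (0 °C to rt) reduces the ester to [2-(benzyloxy)-4-methoxy-6-methylphenyl]methanol F2.
- MnO2 in CH2Cl2 oxidises F2 to 2-(benzyloxy)-4-methoxy-6-methylbenzaldehyde F3.
- Pinnick oxidation (NaClO2, NaH2PO4, 2-methyl-2-butene, t-BuOH–H2O, rt) gives 17. The alkene scavenger protects the electron-rich ring from chlorination.

**Step 2.** The brominative aromatisation can give mixtures of under-brominated and over-brominated material, or side-chain bromination.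

The fallback needs no oxidation at all. It sets out from 1 and comes back at 7, bypassing 4 and 6.
- Compound 1 is converted into its dianion (NaH, then n-BuLi, THF, −78 °C, then reflux).
- The terminal carbanion attacks the ester of a second molecule of 1 in an intermolecular Claisen condensation. This gives methyl 3,5,7-trioxooctanoate F1.
- F1 cyclises in the same flask by intramolecular aldol condensation of C2 onto the C7 ketone. Loss of water aromatises it to 7.

**Further compounds**
F1 | step 2 | methyl 3,5,7-trioxooctanoate | CC(=O)CC(=O)CC(=O)CC(=O)OC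
F2 | step 12 | [2-(benzyloxy)-4-methoxy-6-methylphenyl]methanol | OCc1c(C)cc(OC)cc1OCc1ccccc1
F3 | step 12 | 2-(benzyloxy)-4-methoxy-6-methylbenzaldehyde | O=Cc1c(C)cc(OC)cc1OCc1ccccc1
F4 | step 13 | 4-hydroxy-2-methoxy-6-methylbenzoic acid | OC(=O)c1c(C)cc(O)cc1OC
F5 | step 13 | allyl 4-hydroxy-2-methoxy-6-methylbenzoate | C=CCOC(=O)c1c(C)cc(O)cc1OC
F6 | step 13 | allyl 4-{[2-(benzyloxy)-4-methoxy-6-methylbenzoyl]oxy}-2-methoxy-6-methylbenzoate | C=CCOC(=O)c1c(C)cc(OC(=O)c2c(C)cc(OC)cc2OCc2ccccc2)cc1OC
F7 | step 13 | 4-{[2-(benzyloxy)-4-methoxy-6-methylbenzoyl]oxy}-2-methoxy-6-methylbenzoic acid | OC(=O)c1c(C)cc(OC(=O)c2c(C)cc(OC)cc2OCc2ccccc2)cc1OC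
F8 | step 13 | 4-{[2-(benzyloxy)-4-methoxy-6-methylbenzoyl]oxy}-2-methoxy-6-methylbenzoic trifluoroacetic anhydride | FC(F)(F)C(=O)OC(=O)c1c(C)cc(OC(=O)c2c(C)cc(OC)cc2OCc2ccccc2)cc1OC
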